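## Retrosynthetic overview

- **Feature.** With the lactone labelled O1, C2 (C=O), C3 (quaternary), C4, C5 (CH2), C6 (carbinol carbon on C4) and C7 (benzylic CH2 on C3), the ring atoms O1 and C2–C5 are the five atoms of furan. The bond C4–C6 with its oxygen on C6 is an aromatic aldehyde joined to a furan β-carbon, with C4 and C6 in the anti (threo) relation.
- **Disconnections.** C3–C7 by benzylation of the lactone enolate anti to the C4 substituent (last C–C bond). C2=O and C3–O from the enol ether C2=C3 of the photoadduct (epoxide, benzyl acetal, lactol, lactone). C5–H by reductive cleavage of the temporary oxetane bond C5–O. C4–C6 and C5–O by Paternò–Büchi cycloaddition of furan and vanillin acetate.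
- **Ring order.** The oxetane is fused onto the furan ring in step 1 (cis-fused 2,7-dioxabicyclo[3.2.0]hept-3-ene, aryl exo) and opened in step 3. The five-membered ring is carried as a 2-benzyloxyoxolane and becomes the γ-lactone in step 8.
- **Order of events.** The oxetane acetal is reduced while O1 is still an ether oxygen and the phenol still an acetate, so that only C5–O ionises. The racemate is resolved after ring opening. Acetate is exchanged for silyl before any enolate chemistry.

Key step: step 1

Remark (racemates): compounds 3, 4, 5 and 6 are racemic; names and SMILES show the enantiomer that leads to the target.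

Remark (assumption): in step 4 the lipase is taken to follow Kazlauskas' rule at the benzylic carbinol C6, so the enantiomer needed is the one acylated. Should the enzyme prefer the other enantiomer, the unreacted diol goes into step 5, which then only removes the aryl acetate.

## Route

Step 1
Reactants: 1 furan (large excess, cosolvent); 2 vanillin acetate (4-formyl-2-methoxyphenyl acetate)
Product: 3 racemic exo photoadduct 4-[(1R*,5S*,6R*)-2,7-dioxabicyclo[3.2.0]hept-3-en-6-yl]-2-methoxyphenyl acetate
Conditions: hν (medium-pressure Hg lamp, Pyrex filter, λ > 300 nm), furan/benzene, N2, 0–10 °C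
Reagents that add atoms: none
Why: Paternò–Büchi photocycloaddition, the stepwise [2+2] known for furan and aromatic aldehydes (furan–carbonyl photoaldol): the nπ* triplet of 2 bonds through oxygen to a furan α-carbon (C5) and gives a triplet 1,4-biradical, allylic over the furan residue and benzylic at C6. After intersystem crossing the two radical centres combine to form C4–C6, which closes the oxetane as a four-membered ring by radical recombination on the intact five-membered ring. C4 and C5 must be cis because a four-membered ring can only be fused cis to the five-membered one, and C6 carries the aryl group exo because the biradical conformer that undergoes spin inversion and closure keeps the aryl group turned away from the dihydrofuran ring. The step needs regioselectivity (O to the α-carbon, C to the β-carbon), which follows from the stabilised biradical, exo selectivity as above, and mono-addition, which the large excess of furan secures. The 4-acetoxy group is a weak donor and the 3-methoxy group is not conjugated with the carbonyl, so the reactive nπ* triplet should be kept, and light above 300 nm is absorbed by the aldehyde only. No element of chirality is present, so 3 forms as the racemate, with the C4/C6 relative configuration of the target already fixed.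

Step 2
Reactants: 3
Product: 5 racemic benzyl acetal alcohol 4-[(1S*,3R*,4R*,5S*,6R*)-3-(benzyloxy)-4-hydroxy-2,7-dioxabicyclo[3.2.0]heptan-6-yl]-2-methoxyphenyl acetate, via exo-epoxide 4 (not isolated)
Conditions: dimethyldioxirane (1.1 equiv), acetone/CH2Cl2, −78 → −20 °C; then BnOH (10 equiv), −20 °C → rt
Reagents that add atoms: dimethyldioxirane, CC1(C)OO1; benzyl alcohol, OCc1ccccc1
Why: Glycal-type epoxidation and alcoholysis: the neutral oxidant epoxidises the enol ether C2=C3 on the convex face (anti to the oxetane) and benzyl alcohol opens the epoxide at the acetal carbon C2 with inversion; this removes the enol ether so that later acid cannot aromatise the ring, leaves the acid-labile oxetane acetal alone, and creates two centres (C2, C3) that are both erased later.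

Step 3
Reactants: 5
Product: 6 racemic diol (2S*,3R*,4R*)-2-(benzyloxy)-4-[(R*)-(4-acetoxy-3-methoxyphenyl)(hydroxy)methyl]oxolan-3-ol
Conditions: Et3SiH (5 equiv), BF3·OEt2 (1.5 equiv), CH2Cl2, −78 °C; aq. NaHCO3
Reagents that add atoms: none
Why: Ionic hydrogenation of an acetal: BF3 binds the most basic oxygen (the strained oxetane oxygen), C5–O ionises to the ring oxocarbenium ion stabilised by O1 (still an ether oxygen), and Et3SiH delivers hydride to C5; the C2 benzyl acetal has no strain assistance and is disarmed by the C3 oxygen, the aryl acetate keeps the benzylic C6–O bond from ionising, and neither C4 nor C6 is touched.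

Step 4
Reactants: 6 (racemate)
Product: 7 (R)-(4-acetoxy-3-methoxyphenyl)[(3S,4R,5S)-5-(benzyloxy)-4-hydroxyoxolan-3-yl]methyl acetate
Conditions: immobilised Burkholderia cepacia lipase (lipase PS), vinyl acetate (5 equiv), tert-butyl methyl ether, 30 °C, stopped near half conversion; chromatography
Reagents that add atoms: vinyl acetate, C=COC(C)=O
Why: Lipase-catalysed kinetic resolution by irreversible transesterification with an enol ester: by Kazlauskas' rule the (R)-configured 1-arylalkyl carbinol (aryl in the large pocket) should be acylated faster, so the wanted enantiomer is taken on as the C6 acetate and the slow-reacting enantiomer of 6 is removed as the diol; no stereocentre is formed.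

Step 5
Reactants: 7
Product: 8 triol (2S,3R,4R)-2-(benzyloxy)-4-[(R)-hydroxy(4-hydroxy-3-methoxyphenyl)methyl]oxolan-3-ol
Conditions: iBu2AlH (6 equiv), CH2Cl2, −78 → −40 °C; aq. KNaC4H4O6
Reagents that add atoms: none
Why: Reductive ester cleavage with the aluminium hydride at low temperature frees the phenol and the C6 hydroxyl without ever pairing a phenoxide with a benzylic ester leaving group, which under basic methanolysis would eliminate to a p-quinone methide and scramble C6.

Step 6
Reactants: 8
Product: 9 tris(silyl ether) (2S,3R,4R)-2-(benzyloxy)-3-(tert-butyldimethylsilyloxy)-4-[(R)-(tert-butyldimethylsilyloxy)(4-(tert-butyldimethylsilyloxy)-3-methoxyphenyl)methyl]oxolane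
Conditions: TBSOTf (4 equiv), 2,6-lutidine (6 equiv), CH2Cl2, −78 → 0 °C
Reagents that add atoms: tert-butyldimethylsilyl trifluoromethanesulfonate, CC(C)(C)[Si](C)(C)OS(=O)(=O)C(F)(F)F
Why: Silylation with the silyl triflate and a hindered base protects the phenol, the benzylic C6 hydroxyl and the hindered C3 hydroxyl in one operation as ethers that withstand hydrogenolysis, oxidation and enolate chemistry.

Step 7
Reactants: 9
Product: 10 lactol (3R,4R)-3-(tert-butyldimethylsilyloxy)-4-[(R)-(tert-butyldimethylsilyloxy)(4-(tert-butyldimethylsilyloxy)-3-methoxyphenyl)methyl]oxolan-2-ol (anomer mixture)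
Conditions: H2 (1 atm), Pd/C (10%), EtOAc, rt
Reagents that add atoms: none
Why: Hydrogenolysis of the anomeric benzyl ether over zerovalent palladium under neutral conditions frees the lactol while the silyl ethers, the benzylic one included, are inert; with C6–O capped, only the C5 oxygen can hold C2 in a ring.

Step 8
Reactants: 10
Product: 11 lactone (3R,4R)-3-(tert-butyldimethylsilyloxy)-4-[(R)-(tert-butyldimethylsilyloxy)(4-(tert-butyldimethylsilyloxy)-3-methoxyphenyl)methyl]oxolan-2-one
Conditions: nPr4N[RuO4] (5 mol %), N-methylmorpholine N-oxide (1.5 equiv), 4 Å molecular sieves, CH2Cl2, rt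
Reagents that add atoms: none
Why: Ley–Griffith oxidation of the lactol to the γ-lactone under neutral, non-aqueous conditions leaves the silyl ethers in place; epimerisation at C3 would be of no consequence because C3 is enolised in step 12.

Step 9
Reactants: 12 vanillin
Product: 13 4-(tert-butyldimethylsilyloxy)-3-methoxybenzaldehyde
Conditions: TBSCl (1.2 equiv), imidazole (2.5 equiv), DMF, rt
Reagents that add atoms: tert-butyldimethylsilyl chloride, CC(C)(C)[Si](C)(C)Cl
Why: Imidazole-mediated silylation of the phenol masks the acidic OH before hydride reduction and enolate alkylation.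

Step 10
Reactants: 13
Product: 14 [4-(tert-butyldimethylsilyloxy)-3-methoxyphenyl]methanol
Conditions: NaBH4, MeOH, 0 °C
Reagents that add atoms: none
Why: Borohydride reduction of the aldehyde to the benzylic alcohol; the aryl silyl ether is stable at 0 °C over the short reaction time.

Step 11
Reactants: 14
Product: 15 4-(bromomethyl)-1-(tert-butyldimethylsilyloxy)-2-methoxybenzene
Conditions: CBr4 (1.2 equiv), PPh3 (1.2 equiv), CH2Cl2, 0 °C; used at once
Reagents that add atoms: tetrabromomethane, BrC(Br)(Br)Br
Why: Appel bromination converts the benzylic alcohol to the bromide under neutral conditions that spare the aryl silyl ether.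

Step 12
Reactants: 11; 15
Product: 17 (3S,4R)-3-(tert-butyldimethylsilyloxy)-3-[4-(tert-butyldimethylsilyloxy)-3-methoxybenzyl]-4-[(R)-(tert-butyldimethylsilyloxy)(4-(tert-butyldimethylsilyloxy)-3-methoxyphenyl)methyl]oxolan-2-one, via lithium enolate 16 (not isolated)
Conditions: LiN(iPr)2 (1.1 equiv), THF, −78 °C; then DMPU, 15 (1.5 equiv), −78 → −40 °C
Reagents that add atoms: none
Why: Alkylation of a lactone lithium enolate (α-silyloxy ester enolate) with a benzylic bromide: C3 becomes planar and the electrophile enters the face anti to the bulky C4 substituent, which places the benzyl group trans to C6 and the C3 oxygen cis to it, i.e. the (3S) centre; C4 carries no leaving group, so the enolate cannot eliminate.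

Step 13
Reactants: 17
Product: 18 target (3S,4R)-3-hydroxy-4-[(R)-hydroxy(4-hydroxy-3-methoxyphenyl)methyl]-3-(4-hydroxy-3-methoxybenzyl)oxolan-2-one
Conditions: Bu4NF (6 equiv), AcOH (6 equiv), THF, 0 °C → rt
Reagents that add atoms: none
Why: Fluoride-mediated desilylation buffered with acetic acid removes the two aryl, the secondary benzylic and the tertiary α-carbonyl silyl ethers without generating free alkoxide, which could translactonise onto C2 through the C6 oxygen.

## Compound list

1 | furan | c1ccoc1 | starting material
2 | vanillin acetate (4-formyl-2-methoxyphenyl acetate) | COc1cc(C=O)ccc1OC(C)=O | starting material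
3 | exo photoadduct, 4-[(1R,5S,6R)-2,7-dioxabicyclo[3.2.0]hept-3-en-6-yl]-2-methoxyphenyl acetate (racemic; enantiomer carried on shown) | C1=CO[C@@H]2O[C@@H](c3ccc(OC(C)=O)c(OC)c3)[C@H]12 | intermediate
4 | exo-epoxide of 3, epoxide oxygen anti to the oxetane (racemic; not isolated) | O1[C@@H]2O[C@@H]2[C@H]2[C@H](c3ccc(OC(C)=O)c(OC)c3)O[C@@H]12 | intermediate
5 | 4-[(1S,3R,4R,5S,6R)-3-(benzyloxy)-4-hydroxy-2,7-dioxabicyclo[3.2.0]heptan-6-yl]-2-methoxyphenyl acetate (racemic; enantiomer carried on shown) | O(Cc1ccccc1)[C@@H]1O[C@@H]2O[C@@H](c3ccc(OC(C)=O)c(OC)c3)[C@@H]2[C@H]1O | intermediate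
6 | (2S,3R,4R)-2-(benzyloxy)-4-[(R)-(4-acetoxy-3-methoxyphenyl)(hydroxy)methyl]oxolan-3-ol (racemic; enantiomer carried on shown) | O(Cc1ccccc1)[C@@H]1OC[C@H]([C@@H](O)c2ccc(OC(C)=O)c(OC)c2)[C@H]1O | intermediate
7 | (R)-(4-acetoxy-3-methoxyphenyl)[(3S,4R,5S)-5-(benzyloxy)-4-hydroxyoxolan-3-yl]methyl acetate | O(Cc1ccccc1)[C@@H]1OC[C@H]([C@@H](OC(C)=O)c2ccc(OC(C)=O)c(OC)c2)[C@H]1O | intermediate
8 | (2S,3R,4R)-2-(benzyloxy)-4-[(R)-hydroxy(4-hydroxy-3-methoxyphenyl)methyl]oxolan-3-ol | O(Cc1ccccc1)[C@@H]1OC[C@H]([C@@H](O)c2ccc(O)c(OC)c2)[C@H]1O | intermediate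
9 | (2S,3R,4R)-2-(benzyloxy)-3-(TBS-oxy)-4-[(R)-(TBS-oxy)(4-(TBS-oxy)-3-methoxyphenyl)methyl]oxolane (TBS = tert-butyldimethylsilyl) | O(Cc1ccccc1)[C@@H]1OC[C@H]([C@@H](O[Si](C)(C)C(C)(C)C)c2ccc(O[Si](C)(C)C(C)(C)C)c(OC)c2)[C@H]1O[Si](C)(C)C(C)(C)C | intermediate
10 | (3R,4R)-3-(TBS-oxy)-4-[(R)-(TBS-oxy)(4-(TBS-oxy)-3-methoxyphenyl)methyl]oxolan-2-ol (anomer mixture) | OC1OC[C@H]([C@@H](O[Si](C)(C)C(C)(C)C)c2ccc(O[Si](C)(C)C(C)(C)C)c(OC)c2)[C@H]1O[Si](C)(C)C(C)(C)C | intermediate
11 | (3R,4R)-3-(TBS-oxy)-4-[(R)-(TBS-oxy)(4-(TBS-oxy)-3-methoxyphenyl)methyl]oxolan-2-one | O=C1OC[C@H]([C@@H](O[Si](C)(C)C(C)(C)C)c2ccc(O[Si](C)(C)C(C)(C)C)c(OC)c2)[C@H]1O[Si](C)(C)C(C)(C)C | intermediate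
12 | vanillin | COc1cc(C=O)ccc1O | starting material
13 | 4-(tert-butyldimethylsilyloxy)-3-methoxybenzaldehyde | COc1cc(C=O)ccc1O[Si](C)(C)C(C)(C)C | intermediate
14 | [4-(tert-butyldimethylsilyloxy)-3-methoxyphenyl]methanol | COc1cc(CO)ccc1O[Si](C)(C)C(C)(C)C | intermediate
15 | 4-(bromomethyl)-1-(tert-butyldimethylsilyloxy)-2-methoxybenzene | COc1cc(CBr)ccc1O[Si](C)(C)C(C)(C)C | intermediate
16 | lithium enolate of 11 (not isolated) | [Li]OC1=C(O[Si](C)(C)C(C)(C)C)[C@@H]([C@@H](O[Si](C)(C)C(C)(C)C)c2ccc(O[Si](C)(C)C(C)(C)C)c(OC)c2)CO1 | intermediate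
17 | (3S,4R)-3-(TBS-oxy)-3-[4-(TBS-oxy)-3-methoxybenzyl]-4-[(R)-(TBS-oxy)(4-(TBS-oxy)-3-methoxyphenyl)methyl]oxolan-2-one | COc1cc(C[C@@]2(O[Si](C)(C)C(C)(C)C)C(=O)OC[C@@H]2[C@@H](O[Si](C)(C)C(C)(C)C)c2ccc(O[Si](C)(C)C(C)(C)C)c(OC)c2)ccc1O[Si](C)(C)C(C)(C)C | intermediate
18 | (3S,4R)-3-hydroxy-4-[(R)-hydroxy(4-hydroxy-3-methoxyphenyl)methyl]-3-(4-hydroxy-3-methoxybenzyl)oxolan-2-one (CNP0352022.1) | COc1cc(C[C@@]2(O)C(=O)OC[C@@H]2[C@@H](O)c2ccc(O)c(OC)c2)ccc1O | target

## Step count and risks

Total: 13 steps. Longest linear sequence: 10 steps (steps 1–8, 12, 13).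

**Step 4 (lipase resolution).** The carbinol carbon C6 carries two bulky groups (aryl and a substituted oxolane ring), so acylation may be very slow, may go to the C3 hydroxyl instead, or may discriminate the enantiomers poorly. The fallback is a covalent resolution that sets out from racemic 5 and replaces steps 3–5. The lone C3 hydroxyl of 5 is esterified with (S)-2-methoxy-2-phenylacetic acid (N,N'-dicyclohexylcarbodiimide, DMAP, CH2Cl2). This gives two diastereomers, the (S)-O-methylmandelate of the wanted enantiomer F1 and the (S)-O-methylmandelate of the mirror-image alcohol F2, which are separated by chromatography or crystallisation. F1 is put through the conditions of step 3 to give the ring-opened mandelate F3. K2CO3 in MeOH (0 °C → rt) then removes the mandelate and the aryl acetate together and the route is rejoined at triol 8. No benzylic ester is present at that point, so the quinone methide elimination cannot occur.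

**Step 3 (reductive oxetane opening).** After ionisation the C5 oxocarbenium ion may lose the C4 proton faster than it takes up hydride; the enol ether so formed would expel benzyl alcohol and water and aromatise to a 3-furyl carbinol, with loss of C4. Reduction at the C2 acetal is the second danger. The fallback sets out from 5 and replaces hydride capture by sulfur capture. PhSH (1.5 equiv) and BF3·OEt2 (0.1 equiv) in CH2Cl2 at −78 °C should open the oxetane acetal to the phenylthio acetal F4. Bu3SnH and AIBN in toluene at 80 °C then replace the C5–S bond by C5–H through the α-oxy radical under neutral conditions, and the route is rejoined at 6.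

**Step 12 (enolate benzylation).** The crowded α-silyloxy enolate may react sluggishly with the labile benzylic bromide, which then decomposes, or the silyl group may migrate from the C3 oxygen on warming. The fallback sets out from 11 and uses an aldol reaction followed by deoxygenation. Enolate 16 is formed as in step 12 and treated at −78 °C with aldehyde 13, then with Ac2O, to give the C7-acetoxy adduct F5 (mixture at C7, same anti facial course at C3). Hydrogenolysis (H2, Pd/C, EtOAc) should cleave only the benzylic C7–OAc bond, since the benzylic silyl ether at C6 is inert, and the route is rejoined at 17.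

## Further compounds

F1 | step 4 | (S)-O-methylmandelate of 5, wanted diastereomer | O(Cc1ccccc1)[C@@H]1O[C@@H]2O[C@@H](c3ccc(OC(C)=O)c(OC)c3)[C@@H]2[C@H]1OC(=O)[C@@H](OC)c1ccccc1
F2 | step 4 | (S)-O-methylmandelate of the enantiomer of 5, discarded diastereomer | O(Cc1ccccc1)[C@H]1O[C@H]2O[C@H](c3ccc(OC(C)=O)c(OC)c3)[C@H]2[C@@H]1OC(=O)[C@@H](OC)c1ccccc1
F3 | step 4 | (2S,3R,4R)-2-(benzyloxy)-4-[(R)-(4-acetoxy-3-methoxyphenyl)(hydroxy)methyl]oxolan-3-yl (S)-2-methoxy-2-phenylacetate | O(Cc1ccccc1)[C@@H]1OC[C@H]([C@@H](O)c2ccc(OC(C)=O)c(OC)c2)[C@H]1OC(=O)[C@@H](OC)c1ccccc1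
F4 | step 3 | phenylthio acetal, (2R,3R,4R)-2-(benzyloxy)-4-[(R)-(4-acetoxy-3-methoxyphenyl)(hydroxy)methyl]-5-(phenylsulfanyl)oxolan-3-ol (mixture at C5) | O(Cc1ccccc1)[C@@H]1OC(Sc2ccccc2)[C@H]([C@@H](O)c2ccc(OC(C)=O)c(OC)c2)[C@H]1O
F5 | step 12 | C7-acetoxy analogue of 17 (mixture at C7) | COc1cc(C(OC(C)=O)[C@@]2(O[Si](C)(C)C(C)(C)C)C(=O)OC[C@@H]2[C@@H](O[Si](C)(C)C(C)(C)C)c2ccc(O[Si](C)(C)C(C)(C)C)c(OC)c2)ccc1O[Si](C)(C)C(C)(C)C
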